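The pyran ring is opened by a retro-hetero-Diels–Alder cut into an ortho-quinone methide (from an acyl triketone) and (−)-β-caryophyllene. Caryophyllene numbering is used: C1/C9 cyclobutane fusion, C4–C5 pyran fusion, C8 methylidene carbon. The nine-membered ring is reached by ring expansion: its γ,δ-unsaturated ketone retron C8(=O)–C7–C6–C5=C4 is a Claisen product. In the key step, methylenation of a cyclobutane-fused seven-membered lactone and [3,3] shift of the resulting 2-methylene-7-vinyloxepane form C6–C7, cleave C4–O and deliver the cyclononenone (seven to nine ring atoms). The expected 4Z olefin is then inverted to 4E before the cycloaddition.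

Key step: step 5

Remark: the sense of induction of the chiral Lewis acid in step 1 is assumed to give the 6R photoadduct with the (R)-prolinol-derived catalyst; if the opposite sense is found, the mirror-image catalyst is used.

Step 1
Reactants: 1 cyclohex-2-en-1-one; 2 2-methylpropene (isobutene, excess)
Product: 3 (1R,6R)-7,7-dimethylbicyclo[4.2.0]octan-2-one (cis-fused)
Conditions: hν (366 nm), (R)-3,3-bis(3,5-dimethylphenyl)-1-(2,3,4-trifluorophenyl)tetrahydro-1H,3H-pyrrolo[1,2-c][1,3,2]oxazaborole·AlBr3 (50 mol %), CH2Cl2, −75 °C; work-up over basic Al2O3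
Reagents that add atoms: none
Why: Chiral-Lewis-acid-catalysed enone–alkene [2+2] photocycloaddition: the AlBr3-activated oxazaborolidine binds the enone and shields one face so that the β-carbon (C6 of the bicyclooctanone, the later C1 of the caryophyllane) is set R, head-to-tail regiochemistry places CMe2 on that carbon, and the epimerisable α ring-fusion centre settles cis on basic alumina.

Step 2
Reactants: 3 (1R,6R)-7,7-dimethylbicyclo[4.2.0]octan-2-one
Product: 6 (1R,3E,6R)-3-ethylidene-7,7-dimethylbicyclo[4.2.0]octan-2-one, via lithium aldolate 4 (not isolated), via aldol mesylate 5 (not isolated)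
Conditions: LiN(i-Pr)2, THF, −78 °C; MeCHO; MsCl, −78 to 0 °C; then DBU, rt
Reagents that add atoms: acetaldehyde, CC=O
Why: Aldol condensation: kinetic deprotonation takes place at the methylene α-carbon C3 of the bicyclooctanone and not at the ring-fusion methine, the lithium aldolate is mesylated in the same flask, and E1cB elimination with DBU gives the conjugated E-enone, no lasting stereocentre being formed.

Step 3
Reactants: 6 (1R,3E,6R)-3-ethylidene-7,7-dimethylbicyclo[4.2.0]octan-2-one
Product: 7 (1R,3R,6R)-3-ethenyl-3,7,7-trimethylbicyclo[4.2.0]octan-2-one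
Conditions: KOt-Bu, t-BuOH/THF, 0 °C; MeI
Reagents that add atoms: iodomethane, CI
Why: Deconjugative α-alkylation: γ-deprotonation gives the thermodynamic extended potassium enolate, which is methylated at its α-carbon from the convex face of the cis-fused bicycle to give the α-methyl-α-vinyl quaternary centre (its configuration is erased in step 5, so both epimers serve).

Step 4
Reactants: 7 (1R,3R,6R)-3-ethenyl-3,7,7-trimethylbicyclo[4.2.0]octan-2-one
Product: 8 (1R,4R,7R)-4-ethenyl-4,8,8-trimethyl-3-oxabicyclo[5.2.0]nonan-2-one (seven-membered lactone, cis-fused cyclobutane)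
Conditions: mCPBA, CH2Cl2, 0 °C to rt
Reagents that add atoms: mCPBA (3-chloroperoxybenzoic acid), O=C(OO)c1cccc(Cl)c1
Why: Baeyer–Villiger oxidation: the more substituted, allylic quaternary carbon migrates with retention in preference to the cyclobutyl methine, placing the ring oxygen on C(Me)(vinyl), while the unactivated monosubstituted vinyl group is epoxidised far more slowly.

Step 5
Reactants: 8 (1R,4R,7R)-4-ethenyl-4,8,8-trimethyl-3-oxabicyclo[5.2.0]nonan-2-one
Product: 10 (1R,4Z,9R)-4,11,11-trimethylbicyclo[7.2.0]undec-4-en-8-one (cis-fused), via exocyclic enol ether 9 (not isolated)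
Conditions: Cp2TiMe2, PhMe, 75 °C (dark), then 150 °C (sealed tube)
Reagents that add atoms: dimethyltitanocene Cp2TiMe2, C[Ti](C)(C1C=CC=C1)C1C=CC=C1
Why: On heating, Cp2TiMe2 loses methane to give Cp2Ti=CH2, which methylenates the lactone carbonyl by [2+2] addition and cycloreversion to the exocyclic enol ether 9, whose allyl vinyl ether array C7=C8–O–C4–C5=C6 then undergoes a [3,3]-sigmatropic (Claisen) shift that forms C6–C7, breaks C4–O and leaves C8=O and C4=C5. The closest known reaction type is the Claisen ring expansion of 2-methylene-6-vinyltetrahydropyrans to cyclooct-4-enones. No ring is closed by a cyclisation: the nine-membered carbocycle arises from the seven-membered oxepane by ring expansion (C5, C6 and C7 enter the ring, oxygen leaves it) through a bridged chair-like transition state. No sp3 stereocentre is created, C1 and C9 are untouched, and the C4 centre is traded for olefin geometry, which is expected to be 4Z because the ring tether C3 must stand axial on the chair while the methyl group lies equatorial. The step needs the [3,3] shift to outrun isomerisation of the exocyclic enol ether to its endocyclic isomer and ionisation of the tertiary allylic C4–O bond. The quaternary, fully substituted C4 accelerates the rearrangement and the neutral, non-acidic titanium reagent suppresses both side reactions.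

Step 6
Reactants: 10 (1R,4Z,9R)-4,11,11-trimethylbicyclo[7.2.0]undec-4-en-8-one
Product: 11 (1R,4Z,9S)-4,11,11-trimethylbicyclo[7.2.0]undec-4-en-8-one (trans-fused)
Conditions: KOt-Bu (0.2 equiv), t-BuOH, rt
Reagents that add atoms: none
Why: Base-catalysed enolisation and reprotonation at C9 equilibrates the ring fusion to the trans arrangement, which is expected to be the thermodynamically preferred one in bicyclo[7.2.0]undecan-8-ones, so C9 becomes S under thermodynamic control.

Step 7
Reactants: 11 (1R,4Z,9S)-4,11,11-trimethylbicyclo[7.2.0]undec-4-en-8-one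
Product: 12 isocaryophyllene, (1R,4Z,9S)-4,11,11-trimethyl-8-methylidenebicyclo[7.2.0]undec-4-ene
Conditions: Ph3PCH3Br, KOt-Bu, THF, 0 °C to rt
Reagents that add atoms: methyltriphenylphosphonium bromide, C[P+](c1ccccc1)(c1ccccc1)c1ccccc1.[Br-]
Why: Wittig methylenation converts the C8 ketone into the exocyclic methylidene; the trans ring fusion is the equilibrium configuration under the basic conditions and the isolated Z olefin is untouched.

Step 8
Reactants: 12 isocaryophyllene
Product: 13 isocaryophyllene 4,5-epoxide, (1R,4S,5R,9S)-4,5-epoxy-4,11,11-trimethyl-8-methylidenebicyclo[7.2.0]undecane (cis-epoxide; the 4R,5S face isomer behaves alike)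
Conditions: dimethyldioxirane (1.0 equiv), acetone, −20 to 0 °C
Reagents that add atoms: dimethyldioxirane, CC1(C)OO1
Why: Electrophilic epoxidation with a neutral oxidant is faster at the trisubstituted ring olefin than at the 1,1-disubstituted exocyclic one and adds syn, so the cis-epoxide results; its face isomers need not be controlled because both stereocentres are removed in step 9.

Step 9
Reactants: 13 isocaryophyllene 4,5-epoxide
Product: 16 (−)-β-caryophyllene, (1R,4E,9S)-4,11,11-trimethyl-8-methylidenebicyclo[7.2.0]undec-4-ene, via lithium phosphinoalkoxide 14 (not isolated), via phosphonium betaine 15 (not isolated)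
Conditions: LiPPh2, THF, rt; then MeI, rt
Reagents that add atoms: none
Why: Phosphorus-betaine olefin inversion: diphenylphosphide opens the epoxide by SN2 attack at the secondary carbon C5 with inversion, P-methylation gives the betaine, and syn-elimination of methyl(diphenyl)phosphine oxide through the oxaphosphetane turns the cis-epoxide stereospecifically into the 4E olefin.

Step 10
Reactants: 17 phloroglucinol (benzene-1,3,5-triol); 18 (2S)-2-methylbutanoyl chloride
Product: 19 (2S)-2-methyl-1-(2,4,6-trihydroxyphenyl)butan-1-one
Conditions: AlCl3, PhNO2/CH2Cl2, 0 °C to rt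
Reagents that add atoms: none
Why: Friedel–Crafts acylation of the highly activated arene gives the mono-C-acyl product, and the α-stereocentre is carried over from the acid chloride (kept cold to avoid ketene formation).

Step 11
Reactants: 19 (2S)-2-methyl-1-(2,4,6-trihydroxyphenyl)butan-1-one
Product: 20 3,5-dihydroxy-4,6,6-trimethyl-2-[(2S)-2-methylbutanoyl]cyclohexa-2,4-dien-1-one (enol form of the 2,2,4-trimethyl-6-acylcyclohexane-1,3,5-trione)
Conditions: NaOMe, MeI (3 equiv), MeOH, 0 °C to rt
Reagents that add atoms: iodomethane, CI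
Why: Dearomatising C-methylation of the phloroglucinol enolate (two methyl groups on one free ring carbon and one on the other) gives the enolised β-triketone; the side-chain α-hydrogen is not removed from the delocalised polyanion, so the (2S) centre is retained.

Step 12
Reactants: 20 acyl triketone; 16 (−)-β-caryophyllene
Product: 22 target CNP0591516.2 (trans-fused dihydropyran joining C4–O and C5–CH2 of the caryophyllane to the enolised acyl triketone; 1R,4R,5S,9S in caryophyllene numbering; 2S side chain), via ortho-quinone methide 21 (not isolated)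
Conditions: Ag2O, TEMPO, PhMe, rt to 45 °C
Reagents that add atoms: none
Why: Oxidation of the ring methyl group (Ag2O/TEMPO dehydrogenation) generates the ortho-quinone methide, which undergoes an inverse-electron-demand hetero-Diels–Alder reaction with the strained 4E ring olefin in preference to the exocyclic methylidene, the oxygen bonding to the more substituted C4 and the methylene to C5 suprafacially on the exposed face of the predominant caryophyllene conformers (the face that is also epoxidised preferentially), which sets 4R and 5S by substrate control.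

Compound list
1 | cyclohex-2-en-1-one | O=C1C=CCCC1 | starting material
2 | 2-methylpropene (isobutene) | C=C(C)C | starting material
3 | (1R,6R)-7,7-dimethylbicyclo[4.2.0]octan-2-one | O=C1CCC[C@@H]2[C@H]1CC2(C)C | intermediate
4 | lithium 1-[(1R,6R)-7,7-dimethyl-2-oxobicyclo[4.2.0]octan-3-yl]ethan-1-olate (lithium aldolate, diastereomer mixture) | O=C1C(C(C)[O-])CC[C@@H]2[C@H]1CC2(C)C.[Li+] | intermediate
5 | 1-[(1R,6R)-7,7-dimethyl-2-oxobicyclo[4.2.0]octan-3-yl]ethyl methanesulfonate (diastereomer mixture) | O=C1C(C(C)OS(C)(=O)=O)CC[C@@H]2[C@H]1CC2(C)C | intermediate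
6 | (1R,3E,6R)-3-ethylidene-7,7-dimethylbicyclo[4.2.0]octan-2-one | O=C1/C(=C/C)CC[C@@H]2[C@H]1CC2(C)C | intermediate
7 | (1R,3R,6R)-3-ethenyl-3,7,7-trimethylbicyclo[4.2.0]octan-2-one | O=C1[C@@](C)(C=C)CC[C@@H]2[C@H]1CC2(C)C | intermediate
8 | (1R,4R,7R)-4-ethenyl-4,8,8-trimethyl-3-oxabicyclo[5.2.0]nonan-2-one | O=C1O[C@@](C)(C=C)CC[C@@H]2[C@H]1CC2(C)C | intermediate
9 | (1R,4R,7R)-4-ethenyl-4,8,8-trimethyl-2-methylidene-3-oxabicyclo[5.2.0]nonane | C=C1O[C@@](C)(C=C)CC[C@@H]2[C@H]1CC2(C)C | intermediate
10 | (1R,4Z,9R)-4,11,11-trimethylbicyclo[7.2.0]undec-4-en-8-one | O=C1CC/C=C(C)\CC[C@@H]2[C@H]1CC2(C)C | intermediate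
11 | (1R,4Z,9S)-4,11,11-trimethylbicyclo[7.2.0]undec-4-en-8-one | O=C1CC/C=C(C)\CC[C@@H]2[C@@H]1CC2(C)C | intermediate
12 | isocaryophyllene, (1R,4Z,9S)-4,11,11-trimethyl-8-methylidenebicyclo[7.2.0]undec-4-ene | C=C1CC/C=C(C)\CC[C@@H]2[C@@H]1CC2(C)C | intermediate
13 | (1R,4S,5R,9S)-4,5-epoxy-4,11,11-trimethyl-8-methylidenebicyclo[7.2.0]undecane | C=C1CC[C@H]3O[C@@]3(C)CC[C@@H]2[C@@H]1CC2(C)C | intermediate
14 | lithium (1R,4S,5S,9S)-5-(diphenylphosphanyl)-4,11,11-trimethyl-8-methylidenebicyclo[7.2.0]undecan-4-olate | C=C1CC[C@H](P(c3ccccc3)c3ccccc3)[C@@](C)([O-])CC[C@@H]2[C@@H]1CC2(C)C.[Li+] | intermediate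
15 | (1R,4S,5S,9S)-5-[methyl(diphenyl)phosphaniumyl]-4,11,11-trimethyl-8-methylidenebicyclo[7.2.0]undecan-4-olate (betaine) | C=C1CC[C@H]([P+](C)(c3ccccc3)c3ccccc3)[C@@](C)([O-])CC[C@@H]2[C@@H]1CC2(C)C | intermediate
16 | (−)-β-caryophyllene, (1R,4E,9S)-4,11,11-trimethyl-8-methylidenebicyclo[7.2.0]undec-4-ene | C=C1CC/C=C(C)/CC[C@@H]2[C@@H]1CC2(C)C | intermediate
17 | phloroglucinol | Oc1cc(O)cc(O)c1 | starting material
18 | (2S)-2-methylbutanoyl chloride | O=C(Cl)[C@@H](C)CC | starting material
19 | (2S)-2-methyl-1-(2,4,6-trihydroxyphenyl)butan-1-one | O=C([C@@H](C)CC)c1c(O)cc(O)cc1O | intermediate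
20 | 3,5-dihydroxy-4,6,6-trimethyl-2-[(2S)-2-methylbutanoyl]cyclohexa-2,4-dien-1-one | CC1=C(O)C(C)(C)C(=O)C(C(=O)[C@@H](C)CC)=C1O | intermediate
21 | 5-hydroxy-2,2-dimethyl-6-methylidene-4-[(2S)-2-methylbutanoyl]cyclohex-4-ene-1,3-dione (ortho-quinone methide) | C=C1C(=O)C(C)(C)C(=O)C(C(=O)[C@@H](C)CC)=C1O | intermediate
22 | target CNP0591516.2 | C=C1CC[C@H]2CC3=C(O[C@]2(C)CC[C@@H]2[C@@H]1CC2(C)C)C(C)(C)C(=O)C(C(=O)[C@@H](C)CC)=C3O | target

Total step count: 12. Longest linear sequence: 10 steps (steps 1–9, then step 12); steps 10–11 form the second branch.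

Steps most likely to fail

Step 5 (key step). The exocyclic enol ether may isomerise to the endocyclic one, or the tertiary allylic C–O bond may ionise, at the temperature the thermal shift needs, so the ring expansion could be outrun. The fallback sets out from 8: methylenation at low temperature with Cp2Ti(μ-Cl)(μ-CH2)AlMe2 (THF/PhMe, pyridine, −40 °C to rt) gives 9 as an isolated compound. Treatment with Al(i-Bu)3 in CH2Cl2 at −78 °C to rt then drives a Lewis-acid-promoted ring expansion without heating and reduces the new ketone in the same flask to (1R,4Z,9R)-4,11,11-trimethylbicyclo[7.2.0]undec-4-en-8-ol F1 (C8 epimers). Oxidation with Dess–Martin periodinane returns to the route at 10.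

Step 9. SN2 opening of the hindered trisubstituted medium-ring epoxide by the phosphide may be too slow, and base-induced isomerisation of the epoxide to an allylic alkoxide could compete. The fallback sets out from 13: opening with inversion at C5 by hydroxide (KOH, DMSO/H2O, 100 °C) gives the anti-diol (1R,4S,5S,9S)-4,11,11-trimethyl-8-methylidenebicyclo[7.2.0]undecane-4,5-diol F2. Thiocarbonyldiimidazole with DMAP in hot PhMe converts it into the cyclic 4,5-thionocarbonate F3. Corey–Winter olefin synthesis with 1,3-dimethyl-2-phenyl-1,3,2-diazaphospholidine (THF, 40 °C) then gives the 4E olefin by stereospecific syn-elimination and returns to the route at 16.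

Step 3. Alkylation of the ambident extended enolate may go astray (at the ring-fusion α′-carbon, at the γ-carbon or on oxygen), and over-methylation is possible. The fallback sets out from 3: kinetic methylation (LiN(i-Pr)2, THF, −78 °C; MeI) gives (1R,6R)-3,7,7-trimethylbicyclo[4.2.0]octan-2-one F4 (C3 epimers). Palladium-catalysed α-vinylation of its enolate (Pd2(dba)3, P(t-Bu)3, LiN(SiMe3)2, vinyl bromide, THF/PhMe, rt to 50 °C) then builds the quaternary centre by cross-coupling and returns to the route at 7.

Further compounds
F1 | step 5 | (1R,4Z,9R)-4,11,11-trimethylbicyclo[7.2.0]undec-4-en-8-ol (C8 epimers) | OC1CC/C=C(C)\CC[C@@H]2[C@H]1CC2(C)C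
F2 | step 9 | (1R,4S,5S,9S)-4,11,11-trimethyl-8-methylidenebicyclo[7.2.0]undecane-4,5-diol | C=C1CC[C@H](O)[C@@](C)(O)CC[C@@H]2[C@@H]1CC2(C)C
F3 | step 9 | cyclic 4,5-thionocarbonate of the (1R,4S,5S,9S)-diol | C=C1CC[C@@H]3OC(=S)O[C@@]3(C)CC[C@@H]2[C@@H]1CC2(C)C
F4 | step 3 | (1R,6R)-3,7,7-trimethylbicyclo[4.2.0]octan-2-one (C3 epimers) | O=C1C(C)CC[C@@H]2[C@H]1CC2(C)C
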